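## Structural features

The target is a 2,3-dihydro-1-benzofuran in which benzo ring A is fused to dihydrofuran ring B. C2 carries the catechol ring C, C3 the 3,5-dihydroxyphenyl ring D, C4 a free phenol, and C6 an (E)-ethenyl bridge to the 4-hydroxy-3-methoxyphenyl ring E. C2 and C3 are adjacent stereocentres, both S, with rings C and D trans across ring B; apart from the (E)-alkene they are the only stereochemical elements. The fragile groups are the six free phenols (above all the catechol, which oxidises in air once deprotonated), the stilbene alkene (no hydrogenation, sensitive to acid and light), the benzylic O1–C2 bond para to a ring C oxygen (it can open to a quinone methide), and the single methyl ether on ring E, which rules out methyl ethers as protecting groups elsewhere. The real difficulty is twofold: absolute control of the C2/C3 pair, which has no neighbouring group to direct a reagent, and attachment of the arm at C6, a carbon meta to both ring A oxygens and so out of reach of electrophilic substitution. Ring A carries oxygen on C4 and on C7a, on both sides of C3a, which is the imprint of cyclohexane-1,3-dione reacting through its C2 and one oxygen; the C2–C3 bond with its two aryl groups is the alkene of piceatannol. The key step uses both facts: it joins the dione carbon to C3 and the dione oxygen to C2 while ring A is still saturated, so ring B and both stereocentres arise in one operation and ring A is aromatised afterwards.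

## Logic of the disconnections

**17 ⇒ 16.** Six O–Si bonds are cut. All phenols must be masked through the carbenoid, enolate and organometallic steps, and silicon is the one mask that leaves with fluoride, sparing the ring E methyl ether and the alkene. Nothing is gained in skeleton, but every earlier intermediate becomes non-oxidisable and lipophilic. The forward step must avoid free phenoxides, which would invite catechol oxidation and opening of O1–C2.

**16 ⇒ 11 + 15.** The C6–C(vinyl) bond is cut. It is an sp2–sp2 bond, and cutting it removes ring E together with the preformed (E)-alkene, so 11 and all its precursors contain no second alkene that could compete in the carbenoid step. The forward coupling must retain alkene geometry and use a base mild enough for aryl silyl ethers.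

**15 ⇒ 14 ⇒ 12.** The C–Br bond is traced back to a C–CO2H bond and one O–Si bond is cut. 12 already holds the ring E oxygen pattern and the (E)-propenoate. The forward halodecarboxylation must keep the (E)-geometry and must not brominate the ring, hence the silyl ether.

**11 ⇒ 10.** The C6–B bond is cut back to C6–H. C6 cannot be reached by polar aromatic chemistry, so a sterically governed C–H borylation is the shortest entry and no C6 substituent has to be carried through the key step. The demand is site selectivity for C6 over C7 and over every C–H of rings C and D.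

**10 ⇒ 9 ⇒ 5.** The C4 O–Si bond is cut and two hydrogens are returned to C5 and C6. This brings ring A down to the oxidation level of a cyclohexane-1,3-dione, where C3a lies between two carbonyl-derived carbons and the two ring A oxygens are automatically differentiated (one in ring B, one a ketone). The forward dehydrogenation must act only at C5–C6 and must not aromatise ring B across C2–C3.

**5 ⇒ 2 + 4.** The C3–C3a and O1–C2 bonds are cut. Ring B and both stereocentres vanish and two simple, symmetrical-looking fragments remain. The forward annulation must be regioselective (dione carbon to the ring D side), trans-selective and enantioselective. Silyl ethers on 4 are chosen because the para-silyloxy group of ring C still donates, no O–H is left for insertion, and the bulky groups shield the nucleophilic ring positions.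

**2 ⇒ 1 and 4 ⇒ 3.** The C=N2 bond of 2 and the four O–Si bonds of 4 are cut. Both precursors are catalogue compounds and each needs one routine step. The only demand is a diazo-transfer reagent of low hazard.

## Other disconnections considered

**Alternative 1:** The cut takes ring C off C2 and ring D off C3 and leaves ring A on an alkene, with O1–C2 still open. In the forward step 3,4-bis(methoxymethoxy)phenyllithium A3 adds to boron of the ring A (E)-alkenyl pinacol boronate A2. An arylpalladium species from 3,5-bis(methoxymethoxy)phenyl triflate A4, Pd(OAc)2 and a chiral Mandyphos ligand then binds the alkene and triggers the 1,2-shift of ring C from boron to C2; reductive elimination puts ring D on C3 and gives boronate A1.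
- In favour: three fragments converge in one operation. The ring E arm is already in A2, so C6 of a finished ring A never has to be functionalised; on this point the alternative is the better plan. The ligand class has the stronger record for enantiocontrol, again a point for the alternative. Only C3 must be right, since later closure of O1–C2 through the para-oxygenated benzylic carbon should be trans-selective.
- Against: C3 becomes a triarylmethine next to a 2,6-dioxygenated ring, a steric demand far beyond the lightly substituted alkenyl boronates for which the reaction is secure. β-Aryl alkenyl boronate complexes can also transfer the alkenyl group to palladium directly, and the stilbene alkene of A2 can intercept the arylpalladium. A2 is itself a long synthesis. After A1 come C–B oxidation, acid removal of seven methoxymethyl ethers beside an acid-sensitive stilbene, and ring closure.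
- Comparison: both plans stretch an asymmetric metal-catalysed step beyond its proven scope, the alternative in sterics, the chosen plan in enantiocontrol. In step count (an estimated 14 to 16 against 10) and in protecting-group simplicity the chosen plan is ahead.

**Alternative 2:** The cut opens ring A at C3a–C4 and C7–C7a, so the aromatic ring is built last around a preset C3. In the forward step the chiral ynol silyl ether A6 and cyclobutenone A7 are heated: A7 opens to a vinylketene, which adds (2+2) to A6, and a 4π opening, a 6π closure and tautomerisation give phenol A5.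
- In favour: the substitution pattern of ring A is unambiguous and the C6 carbon is in place; this is better than a C–H borylation. The key step is neutral, thermal and creates no stereocentre, so C2 and C3 can come from established asymmetric chemistry; on reliability of absolute control the alternative is also better.
- Against: A6 is the hard part. Its 1,2-diaryl stereodiad must be made first, and the benzylic, propargylic C3–H is then exposed to the strong bases needed to form an ynol ether. A7 is a sensitive ketone with its own synthesis. After A5 the route needs ring closure with inversion at C2 (A5 carries C2 in the opposite sense; ring A is symmetric about the C3a–C6 axis, so either oxygen may close), oxidation of the CH2O group and olefination. Four benzyl ethers must then be removed without hydrogenation, that is with a Lewis acid that threatens the methyl ether.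
- Comparison: the alternative builds what the chosen plan buys as a dione. Its pericyclic key step is the more predictable one, but the step count (well over 20 against 10) is far worse.

**Alternative 3:** The cut is C3–C3a, read backwards as expansion of ring B to the pyranone of a flavanone. In the forward step the 3-diazoflavanone A9 is irradiated in wet THF: N2 leaves, the ring A carbon shifts from the carbonyl carbon to C3 (Wolff rearrangement), and water traps the ketene as acid A8.
- In favour: C2 comes from the chiral pool, since (2S)-eriodictyol A10 has the C2 arrangement of the target, so no asymmetric step is needed. This is better than the chosen plan provided the centre survives. The key step is metal-free, dependable and releases only N2, equal to the chosen key step in atom economy and better in precedent.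
- Against: a flavanone loses its C2 configuration by reversible opening to the chalcone under base, exactly the conditions needed to place a diazo group next to the ketone. A8 has a carboxyl group where ring D belongs, so a decarboxylative arylation through a C3 radical is needed, with trans selectivity resting on substrate bias alone. A10 has oxygen where C6 needs carbon, and the benzyl and diphenylmethylene groups again cannot be removed by hydrogenolysis.
- Comparison: two of the three substituents of the bicycle (ring D and the arm) must be exchanged after the key step, whereas the chosen key step installs both aryl groups at once. The step count (an estimated 16 to 18 against 10) favours the chosen plan.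

Key step: step 3

Assumption: the facial preference of Rh2(PTTL)4 in step 3 cannot be predicted with confidence; the enantiomer of this catalyst is chosen so that the (2S,3S) series is formed.

Abbreviations: TBS = tert-butyldimethylsilyl; ArC = 3,4-bis(TBS-oxy)phenyl (protected ring C); ArD = 3,5-bis(TBS-oxy)phenyl (protected ring D); p-ABSA = 4-acetamidobenzenesulfonyl azide; dtbpy = 4,4'-di-tert-butyl-2,2'-bipyridine.

## Route

Step 1
Reactants: 1 cyclohexane-1,3-dione
Product: 2 2-diazocyclohexane-1,3-dione
Conditions: p-ABSA (1.05 equiv), Et3N (1.2 equiv), MeCN, 0 °C to rt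
Reagents that add atoms: 4-acetamidobenzenesulfonyl azide, CC(=O)Nc1ccc(cc1)S(=O)(=O)N=[N+]=[N-]
Why: Regitz diazo transfer: the ammonium enolate of the 1,3-dione attacks the terminal azide nitrogen and the triazene collapses to the diazo compound and the sulfonamide. p-ABSA is chosen as the least shock-sensitive common transfer reagent, and its by-product is removed by filtration or aqueous base.

Step 2
Reactants: 3 piceatannol
Product: 4 (E)-3,3',4,5'-tetrakis(TBS-oxy)stilbene
Conditions: TBSCl (5 equiv), imidazole (10 equiv), DMF, rt
Reagents that add atoms: tert-butyldimethylsilyl chloride, CC(C)(C)[Si](C)(C)Cl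
Why: Imidazole-mediated silylation of phenols; all four oxygens must be capped because a free O–H would undergo O–H insertion with the carbenoid of step 3. Silicon is chosen so that the final deprotection can use fluoride, which spares the ring E methyl ether and the alkene.

Step 3
Reactants: 2 2-diazocyclohexane-1,3-dione; 4 (E)-3,3',4,5'-tetrakis(TBS-oxy)stilbene
Product: 5 (2S,3S)-2-ArC-3-ArD-3,5,6,7-tetrahydro-1-benzofuran-4(2H)-one
Conditions: Rh2(PTTL)4 (2 mol%, the enantiomer that gives 2S,3S), dry PhCF3, 40 °C, 2 (1.5 equiv) added over 6 h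
Reagents that add atoms: none
Why: Proposed new method: Rh2(PTTL)4 should expel N2 from 2 to give an electrophilic divalent-rhodium carbenoid flanked by two acyl groups, which attacks the alkene of 4 at the carbon bearing ring D (C3–C3a), because the positive charge developing on the other carbon is delocalised onto the para-silyloxy oxygen of ring C; the rhodium-bound dione enolate oxygen then closes on that benzylic cation (O1–C2), a stepwise formal (3+2) annulation and not a concerted cycloaddition (a donor–acceptor cyclopropane that ring-expands would converge on the same product). The closest known reaction type is the Rh2 carboxylate-catalysed formal (3+2) cycloaddition of 2-diazocyclohexane-1,3-dione with styrenes and vinyl ethers to give dihydrofurans, and the oxidative radical annulation of cyclohexane-1,3-diones with stilbenes shows that a trans-1,2-diarylalkene can accept the dione in this sense; what is not established is high enantioselectivity with a 1,2-diarylalkene. Ring B closes in a 5-exo-trig sense when the cation is written in its quinoid oxocarbenium form, the C2=C(aryl) bond lying outside the new ring. C3 is set in the C–C bond-forming event, where the phthalimido-tert-leucinate ligands must differentiate the two alkene faces (catalyst control). C2 is set in the ring closure relative to C3: the freely rotating cation closes so that rings C and D end up trans (substrate control), as expected from the (E)-alkene and from the thermodynamic preference. The step needs regioselectivity (secured by the para-oxygen of ring C, ring D having only meta-oxygens), chemoselectivity for the alkene over the electron-rich arenes (helped by the bulky silyl groups beside the nucleophilic ring positions and by the absence of any O–H), diastereoselectivity (stepwise closure) and enantioselectivity (catalyst only). Slow addition of 2 keeps the carbenoid concentration low so that the hindered alkene can compete.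

Step 4
Reactants: 5 (2S,3S)-2-ArC-3-ArD-3,5,6,7-tetrahydro-1-benzofuran-4(2H)-one
Product: 9 (2S,3S)-2-ArC-3-ArD-2,3-dihydro-1-benzofuran-4-ol, via C5 phenylselanyl ketone 6 (not isolated), via selenoxide 7 (not isolated), via dienone tautomer 8 (not isolated)
Conditions: LiN(iPr)2 (1.15 equiv), THF, −78 °C; PhSeCl (1.2 equiv), −78 °C; then H2O2 (30%), pyridine, CH2Cl2, 0 °C to rt
Reagents that add atoms: none
Why: Kinetic deprotonation of the vinylogous ester at C5, selenenylation and selenoxide syn-elimination towards C6 give the cross-conjugated dienone 8, whose enolisation to the phenol is driven by aromaticity. The oxidation is confined to the carbonyl-activated C5–C6 bond and C3a bears no hydrogen, so C2 and C3 are not touched and ring B is not aromatised.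

Step 5
Reactants: 9 (2S,3S)-2-ArC-3-ArD-2,3-dihydro-1-benzofuran-4-ol
Product: 10 (2S,3S)-2-ArC-3-ArD-4-(TBS-oxy)-2,3-dihydro-1-benzofuran
Conditions: TBSOTf (1.3 equiv), 2,6-lutidine (2 equiv), CH2Cl2, 0 °C
Reagents that add atoms: tert-butyldimethylsilyl trifluoromethanesulfonate, CC(C)(C)[Si](C)(C)OS(=O)(=O)C(F)(F)F
Why: Silylation of a hindered phenol with the silyl triflate; the bulky ether shields C5 in the borylation and keeps the acidic O–H away from the iridium boryl catalyst.

Step 6
Reactants: 10 (2S,3S)-2-ArC-3-ArD-4-(TBS-oxy)-2,3-dihydro-1-benzofuran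
Product: 11 (2S,3S)-2-ArC-3-ArD-4-(TBS-oxy)-6-(4,4,5,5-tetramethyl-1,3,2-dioxaborolan-2-yl)-2,3-dihydro-1-benzofuran
Conditions: [Ir(OMe)(cod)]2 (2.5 mol%), dtbpy (5 mol%), B2pin2 (1.0 equiv), THF, 60 °C
Reagents that add atoms: bis(pinacolato)diboron, CC1(C)OB(OC1(C)C)B1OC(C)(C)C(C)(C)O1
Why: Iridium-catalysed aromatic C–H borylation is governed by sterics: C6–H is the only aryl C–H of 10 flanked by two hydrogens, whereas C5–H and every C–H of rings C and D have at least one ortho substituent. C7–H, next to the small ring oxygen, is the one serious competitor and is treated among the uncertain steps.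

Step 7
Reactants: 12 ferulic acid
Product: 14 (E)-3-[4-(TBS-oxy)-3-methoxyphenyl]prop-2-enoic acid, via silyl ester 13 (not isolated)
Conditions: TBSCl (2.4 equiv), imidazole (5 equiv), DMF, rt; then AcOH/THF/H2O, rt
Reagents that add atoms: tert-butyldimethylsilyl chloride, CC(C)(C)[Si](C)(C)Cl
Why: Both acidic sites are silylated and the far more labile silyl ester is then hydrolysed selectively. The phenol must be masked because NBS would otherwise brominate ring E in step 8.

Step 8
Reactants: 14 (E)-3-[4-(TBS-oxy)-3-methoxyphenyl]prop-2-enoic acid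
Product: 15 (E)-1-(2-bromoethenyl)-4-(TBS-oxy)-3-methoxybenzene
Conditions: NBS (1.05 equiv), LiOAc (0.2 equiv), MeCN/H2O (97:3), rt, dark
Reagents that add atoms: N-bromosuccinimide, O=C1CCC(=O)N1Br
Why: Catalytic Hunsdiecker-type bromodecarboxylation of an electron-rich cinnamic acid: carboxylate-assisted bromination of the alkene is followed by decarboxylative elimination, which returns the (E)-bromoalkene. The para-silyloxy group supplies the benzylic cation stabilisation on which this variant depends.

Step 9
Reactants: 11 (2S,3S)-2-ArC-3-ArD-4-(TBS-oxy)-6-(4,4,5,5-tetramethyl-1,3,2-dioxaborolan-2-yl)-2,3-dihydro-1-benzofuran; 15 (E)-1-(2-bromoethenyl)-4-(TBS-oxy)-3-methoxybenzene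
Product: 16 (2S,3S)-2-ArC-3-ArD-4-(TBS-oxy)-6-[(E)-2-(4-(TBS-oxy)-3-methoxyphenyl)ethenyl]-2,3-dihydro-1-benzofuran
Conditions: Pd(dppf)Cl2 (5 mol%), K3PO4 (3 equiv, 2 M aq), THF, 50 °C, degassed
Reagents that add atoms: none
Why: Suzuki–Miyaura coupling of an aryl pinacol boronate with an alkenyl bromide; oxidative addition and reductive elimination at palladium retain the (E)-geometry. The phosphate base at 50 °C is chosen to spare the aryl silyl ethers, and any partly desilylated material converges on 17 in step 10.

Step 10
Reactants: 16 (2S,3S)-2-ArC-3-ArD-4-(TBS-oxy)-6-[(E)-2-(4-(TBS-oxy)-3-methoxyphenyl)ethenyl]-2,3-dihydro-1-benzofuran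
Product: 17 (2S,3S)-2-(3,4-dihydroxyphenyl)-3-(3,5-dihydroxyphenyl)-6-[(E)-2-(4-hydroxy-3-methoxyphenyl)ethenyl]-2,3-dihydro-1-benzofuran-4-ol (CNP0199755.1)
Conditions: Bu4NF (7.5 equiv), AcOH (7.5 equiv), THF, 0 °C to rt, argon, dark
Reagents that add atoms: none
Why: Fluoride cleaves all six Si–O bonds, driven by the strong Si–F bond, while the aryl methyl ether and the alkene are inert. The AcOH buffer keeps the phenols protonated, which should suppress air oxidation of the catechol and base-induced opening of O1–C2 through a quinone methide, so the C2/C3 configuration is retained.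

## Compound list

1 | cyclohexane-1,3-dione | O=C1CCCC(=O)C1 | starting material
2 | 2-diazocyclohexane-1,3-dione | [N-]=[N+]=C1C(=O)CCCC1=O | intermediate
3 | piceatannol | Oc1cc(O)cc(/C=C/c2ccc(O)c(O)c2)c1 | starting material
4 | (E)-3,3',4,5'-tetrakis(tert-butyldimethylsilyloxy)stilbene | CC(C)(C)[Si](C)(C)Oc1ccc(/C=C/c2cc(O[Si](C)(C)C(C)(C)C)cc(O[Si](C)(C)C(C)(C)C)c2)cc1O[Si](C)(C)C(C)(C)C | intermediate
5 | (2S,3S)-2-ArC-3-ArD-3,5,6,7-tetrahydro-1-benzofuran-4(2H)-one | O=C1CCCC2=C1[C@H](c1cc(O[Si](C)(C)C(C)(C)C)cc(O[Si](C)(C)C(C)(C)C)c1)[C@@H](c1ccc(O[Si](C)(C)C(C)(C)C)c(O[Si](C)(C)C(C)(C)C)c1)O2 | intermediate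
6 | (2S,3S)-2-ArC-3-ArD-5-(phenylselanyl)-3,5,6,7-tetrahydro-1-benzofuran-4(2H)-one (C5 epimers) | O=C1C([Se]c3ccccc3)CCC2=C1[C@H](c1cc(O[Si](C)(C)C(C)(C)C)cc(O[Si](C)(C)C(C)(C)C)c1)[C@@H](c1ccc(O[Si](C)(C)C(C)(C)C)c(O[Si](C)(C)C(C)(C)C)c1)O2 | intermediate (not isolated)
7 | (2S,3S)-2-ArC-3-ArD-5-(benzeneseleninyl)-3,5,6,7-tetrahydro-1-benzofuran-4(2H)-one | O=C1C([Se](=O)c3ccccc3)CCC2=C1[C@H](c1cc(O[Si](C)(C)C(C)(C)C)cc(O[Si](C)(C)C(C)(C)C)c1)[C@@H](c1ccc(O[Si](C)(C)C(C)(C)C)c(O[Si](C)(C)C(C)(C)C)c1)O2 | intermediate (not isolated)
8 | (2S,3S)-2-ArC-3-ArD-3,7-dihydro-1-benzofuran-4(2H)-one (keto tautomer of 9) | O=C1C=CCC2=C1[C@H](c1cc(O[Si](C)(C)C(C)(C)C)cc(O[Si](C)(C)C(C)(C)C)c1)[C@@H](c1ccc(O[Si](C)(C)C(C)(C)C)c(O[Si](C)(C)C(C)(C)C)c1)O2 | intermediate (not isolated)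
9 | (2S,3S)-2-ArC-3-ArD-2,3-dihydro-1-benzofuran-4-ol | Oc1cccc2c1[C@H](c1cc(O[Si](C)(C)C(C)(C)C)cc(O[Si](C)(C)C(C)(C)C)c1)[C@@H](c1ccc(O[Si](C)(C)C(C)(C)C)c(O[Si](C)(C)C(C)(C)C)c1)O2 | intermediate
10 | (2S,3S)-2-ArC-3-ArD-4-(tert-butyldimethylsilyloxy)-2,3-dihydro-1-benzofuran | CC(C)(C)[Si](C)(C)Oc1cccc2c1[C@H](c1cc(O[Si](C)(C)C(C)(C)C)cc(O[Si](C)(C)C(C)(C)C)c1)[C@@H](c1ccc(O[Si](C)(C)C(C)(C)C)c(O[Si](C)(C)C(C)(C)C)c1)O2 | intermediate
11 | (2S,3S)-2-ArC-3-ArD-4-(tert-butyldimethylsilyloxy)-6-(4,4,5,5-tetramethyl-1,3,2-dioxaborolan-2-yl)-2,3-dihydro-1-benzofuran | CC(C)(C)[Si](C)(C)Oc1cc(B3OC(C)(C)C(C)(C)O3)cc2c1[C@H](c1cc(O[Si](C)(C)C(C)(C)C)cc(O[Si](C)(C)C(C)(C)C)c1)[C@@H](c1ccc(O[Si](C)(C)C(C)(C)C)c(O[Si](C)(C)C(C)(C)C)c1)O2 | intermediate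
12 | ferulic acid | COc1cc(/C=C/C(=O)O)ccc1O | starting material
13 | tert-butyldimethylsilyl (E)-3-[4-(tert-butyldimethylsilyloxy)-3-methoxyphenyl]prop-2-enoate | COc1cc(/C=C/C(=O)O[Si](C)(C)C(C)(C)C)ccc1O[Si](C)(C)C(C)(C)C | intermediate (not isolated)
14 | (E)-3-[4-(tert-butyldimethylsilyloxy)-3-methoxyphenyl]prop-2-enoic acid | COc1cc(/C=C/C(=O)O)ccc1O[Si](C)(C)C(C)(C)C | intermediate
15 | (E)-1-(2-bromoethenyl)-4-(tert-butyldimethylsilyloxy)-3-methoxybenzene | COc1cc(/C=C/Br)ccc1O[Si](C)(C)C(C)(C)C | intermediate
16 | (2S,3S)-2-ArC-3-ArD-4-(tert-butyldimethylsilyloxy)-6-[(E)-2-(4-(tert-butyldimethylsilyloxy)-3-methoxyphenyl)ethenyl]-2,3-dihydro-1-benzofuran | COc1cc(/C=C/c2cc(O[Si](C)(C)C(C)(C)C)c3c(c2)O[C@H](c2ccc(O[Si](C)(C)C(C)(C)C)c(O[Si](C)(C)C(C)(C)C)c2)[C@H]3c2cc(O[Si](C)(C)C(C)(C)C)cc(O[Si](C)(C)C(C)(C)C)c2)ccc1O[Si](C)(C)C(C)(C)C | intermediate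
17 | (2S,3S)-2-(3,4-dihydroxyphenyl)-3-(3,5-dihydroxyphenyl)-6-[(E)-2-(4-hydroxy-3-methoxyphenyl)ethenyl]-2,3-dihydro-1-benzofuran-4-ol | COc1cc(/C=C/c2cc(O)c3c(c2)O[C@H](c2ccc(O)c(O)c2)[C@H]3c2cc(O)cc(O)c2)ccc1O | target

## Step count and uncertain steps

Total step count: 10. Longest linear sequence: 7 (step 1 or step 2, then steps 3, 4, 5, 6, 9 and 10); the ring E branch (steps 7 and 8) joins at step 9.

**Step 3 (the step labelled as a new method).**
- What may go wrong: poor facial discrimination, because the chiral carboxylate must tell apart the two faces of a nearly symmetrical trans-diarylalkene in a stepwise, charge-separated pathway. In addition the hindered alkene may capture the carbenoid slowly, so that carbenoid decay or electrophilic attack on the electron-rich ring D takes over.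
- Fallback with known chemistry, from 1 and 4, returning at 5: oxidative radical annulation with Mn(OAc)3·2H2O (2.2 equiv) in AcOH at 60 °C. Trivalent manganese oxidises the enol of 1 to an electrophilic radical, which adds at the ring D carbon; the ring C benzylic radical is oxidised to the cation and trapped by the enol oxygen. This should give the trans ketone as the racemate, that is 5 together with its mirror image (2R,3R)-2-ArC-3-ArD-3,5,6,7-tetrahydro-1-benzofuran-4(2H)-one F1. The two are separated by preparative supercritical-fluid chromatography on a polysaccharide chiral stationary phase, and 5 re-enters at step 4.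

**Step 6.**
- What may go wrong: competing borylation at C7, because the ring oxygen is small and acidifies the neighbouring C–H, plus some double borylation.
- Fallback, from 4, returning at 16, with the C6 carbon built into the dione so that no C–H selection is needed:
  - Commercial ethyl 3,5-dioxocyclohexane-1-carboxylate F3 is converted by the diazo transfer of step 1 into ethyl 4-diazo-3,5-dioxocyclohexane-1-carboxylate F4.
  - Annulation with 4 as in step 3 (or by the manganese variant above) should give ethyl (2S,3S)-2-ArC-3-ArD-4-oxo-2,3,4,5,6,7-hexahydro-1-benzofuran-6-carboxylate F5, whose C6 epimers are of no consequence.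
  - The selenoxide dehydrogenation of step 4 gives ethyl (2S,3S)-2-ArC-3-ArD-4-hydroxy-2,3-dihydro-1-benzofuran-6-carboxylate F6, and silylation as in step 5 gives ethyl (2S,3S)-2-ArC-3-ArD-4-(TBS-oxy)-2,3-dihydro-1-benzofuran-6-carboxylate F7.
  - iBu2AlH (CH2Cl2, −78 °C) reduces the ester to [(2S,3S)-2-ArC-3-ArD-4-(TBS-oxy)-2,3-dihydro-1-benzofuran-6-yl]methanol F8, and MnO2 oxidises it to (2S,3S)-2-ArC-3-ArD-4-(TBS-oxy)-2,3-dihydro-1-benzofuran-6-carbaldehyde F9.
  - The ring E partner comes from vanillyl alcohol F10: a Michaelis–Arbuzov reaction with P(OEt)3 and ZnI2 gives diethyl [(4-hydroxy-3-methoxyphenyl)methyl]phosphonate F11, and TBSCl/imidazole gives diethyl {[4-(TBS-oxy)-3-methoxyphenyl]methyl}phosphonate F12.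
  - Horner–Wadsworth–Emmons olefination of F9 with the anion of F12 (NaN(SiMe3)2, THF, 0 °C) should give 16 with the (E)-alkene.

**Step 4.**
- What may go wrong: electrophilic selenenylation of the newly formed, electron-rich phenol by the selenenic acid by-product, and incomplete or double selenenylation of the enolate.
- Fallback, from 5, returning at 9: LiN(iPr)2 and Me3SiCl (THF, −78 °C) give (2S,3S)-2-ArC-3-ArD-4-(trimethylsilyloxy)-2,3,6,7-tetrahydro-1-benzofuran F2. Pd(OAc)2 (1.1 equiv, MeCN, rt) dehydrogenates it (Saegusa–Ito oxidation) to dienone 8, which tautomerises to 9.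

**Step 9.**
- What may go wrong: loss of phenolic silyl groups under aqueous base, giving mixtures that are hard to purify, and protodeboronation of the electron-rich boronate.
- Fallback, from 11, returning at 16: a base-free oxidative Heck coupling. Commercial 2-methoxy-4-vinylphenol F13 is silylated (TBSCl, imidazole) to 4-ethenyl-1-(TBS-oxy)-2-methoxybenzene F14. This is coupled with 11 under Pd(OAc)2 (5 mol%), 2,9-dimethyl-1,10-phenanthroline and O2 (1 atm) in DMF at 50 °C; arylpalladium addition to the terminal alkene carbon and β-hydride elimination should give the (E)-stilbene 16.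

## Further compounds

F1 | step 3 | (2R,3R)-2-ArC-3-ArD-3,5,6,7-tetrahydro-1-benzofuran-4(2H)-one (enantiomer of 5) | O=C1CCCC2=C1[C@@H](c1cc(O[Si](C)(C)C(C)(C)C)cc(O[Si](C)(C)C(C)(C)C)c1)[C@H](c1ccc(O[Si](C)(C)C(C)(C)C)c(O[Si](C)(C)C(C)(C)C)c1)O2
F2 | step 4 | (2S,3S)-2-ArC-3-ArD-4-(trimethylsilyloxy)-2,3,6,7-tetrahydro-1-benzofuran | C[Si](C)(C)OC1=CCCC2=C1[C@H](c1cc(O[Si](C)(C)C(C)(C)C)cc(O[Si](C)(C)C(C)(C)C)c1)[C@@H](c1ccc(O[Si](C)(C)C(C)(C)C)c(O[Si](C)(C)C(C)(C)C)c1)O2
F3 | step 6 | ethyl 3,5-dioxocyclohexane-1-carboxylate | CCOC(=O)C1CC(=O)CC(=O)C1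
F4 | step 6 | ethyl 4-diazo-3,5-dioxocyclohexane-1-carboxylate | CCOC(=O)C1CC(=O)C(=[N+]=[N-])C(=O)C1
F5 | step 6 | ethyl (2S,3S)-2-ArC-3-ArD-4-oxo-2,3,4,5,6,7-hexahydro-1-benzofuran-6-carboxylate (C6 epimers) | CCOC(=O)C1CC(=O)C2=C(C1)O[C@H](c1ccc(O[Si](C)(C)C(C)(C)C)c(O[Si](C)(C)C(C)(C)C)c1)[C@H]2c1cc(O[Si](C)(C)C(C)(C)C)cc(O[Si](C)(C)C(C)(C)C)c1
F6 | step 6 | ethyl (2S,3S)-2-ArC-3-ArD-4-hydroxy-2,3-dihydro-1-benzofuran-6-carboxylate | CCOC(=O)c1cc(O)c2c(c1)O[C@H](c1ccc(O[Si](C)(C)C(C)(C)C)c(O[Si](C)(C)C(C)(C)C)c1)[C@H]2c1cc(O[Si](C)(C)C(C)(C)C)cc(O[Si](C)(C)C(C)(C)C)c1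
F7 | step 6 | ethyl (2S,3S)-2-ArC-3-ArD-4-(tert-butyldimethylsilyloxy)-2,3-dihydro-1-benzofuran-6-carboxylate | CCOC(=O)c1cc(O[Si](C)(C)C(C)(C)C)c2c(c1)O[C@H](c1ccc(O[Si](C)(C)C(C)(C)C)c(O[Si](C)(C)C(C)(C)C)c1)[C@H]2c1cc(O[Si](C)(C)C(C)(C)C)cc(O[Si](C)(C)C(C)(C)C)c1
F8 | step 6 | [(2S,3S)-2-ArC-3-ArD-4-(tert-butyldimethylsilyloxy)-2,3-dihydro-1-benzofuran-6-yl]methanol | OCc1cc(O[Si](C)(C)C(C)(C)C)c2c(c1)O[C@H](c1ccc(O[Si](C)(C)C(C)(C)C)c(O[Si](C)(C)C(C)(C)C)c1)[C@H]2c1cc(O[Si](C)(C)C(C)(C)C)cc(O[Si](C)(C)C(C)(C)C)c1
F9 | step 6 | (2S,3S)-2-ArC-3-ArD-4-(tert-butyldimethylsilyloxy)-2,3-dihydro-1-benzofuran-6-carbaldehyde | O=Cc1cc(O[Si](C)(C)C(C)(C)C)c2c(c1)O[C@H](c1ccc(O[Si](C)(C)C(C)(C)C)c(O[Si](C)(C)C(C)(C)C)c1)[C@H]2c1cc(O[Si](C)(C)C(C)(C)C)cc(O[Si](C)(C)C(C)(C)C)c1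
F10 | step 6 | vanillyl alcohol | COc1cc(CO)ccc1O
F11 | step 6 | diethyl [(4-hydroxy-3-methoxyphenyl)methyl]phosphonate | CCOP(=O)(OCC)Cc1ccc(O)c(OC)c1
F12 | step 6 | diethyl {[4-(tert-butyldimethylsilyloxy)-3-methoxyphenyl]methyl}phosphonate | CCOP(=O)(OCC)Cc1ccc(O[Si](C)(C)C(C)(C)C)c(OC)c1
F13 | step 9 | 2-methoxy-4-vinylphenol | C=Cc1ccc(O)c(OC)c1
F14 | step 9 | 4-ethenyl-1-(tert-butyldimethylsilyloxy)-2-methoxybenzene | C=Cc1ccc(O[Si](C)(C)C(C)(C)C)c(OC)c1
A1 | alternative 1 | 1,2,2-triarylethyl pinacol boronate (boron on C2, C3 as in the target) | CC1(C)OB(OC1(C)C)[C@@H](c1ccc(OCOC)c(OCOC)c1)[C@H](c1c(OCOC)cc(/C=C/c2ccc(OCOC)c(OC)c2)cc1OCOC)c1cc(OCOC)cc(OCOC)c1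
A2 | alternative 1 | 2-[(E)-2-{2,6-bis(methoxymethoxy)-4-[(E)-2-(3-methoxy-4-(methoxymethoxy)phenyl)ethenyl]phenyl}ethenyl]-4,4,5,5-tetramethyl-1,3,2-dioxaborolane | CC1(C)OB(/C=C/c2c(OCOC)cc(/C=C/c3ccc(OCOC)c(OC)c3)cc2OCOC)OC1(C)C
A3 | alternative 1 | 3,4-bis(methoxymethoxy)phenyllithium | [Li]c1ccc(OCOC)c(OCOC)c1
A4 | alternative 1 | 3,5-bis(methoxymethoxy)phenyl trifluoromethanesulfonate | COCOc1cc(OCOC)cc(OS(=O)(=O)C(F)(F)F)c1
A5 | alternative 2 | ring A phenol with the open C2–C3 chain (C4–OH free, C7a–O-triisopropylsilyl, C6–CH2O-TBS) | CC(C)(C)[Si](C)(C)O[C@@H](c1ccc(OCc2ccccc2)c(OCc2ccccc2)c1)[C@H](c1c(O)cc(CO[Si](C)(C)C(C)(C)C)cc1O[Si](C(C)C)(C(C)C)C(C)C)c1cc(OCc2ccccc2)cc(OCc2ccccc2)c1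
A6 | alternative 2 | chiral ynol triisopropylsilyl ether carrying the C2–C3 diaryl unit | CC(C)[Si](C(C)C)(C(C)C)OC#C[C@H](c1cc(OCc2ccccc2)cc(OCc2ccccc2)c1)[C@@H](O[Si](C)(C)C(C)(C)C)c1ccc(OCc2ccccc2)c(OCc2ccccc2)c1
A7 | alternative 2 | 3-[(tert-butyldimethylsilyloxy)methyl]cyclobut-2-en-1-one | O=C1C=C(CO[Si](C)(C)C(C)(C)C)C1
A8 | alternative 3 | 2-aryl-4-(benzyloxy)-6-(methoxycarbonyl)-2,3-dihydro-1-benzofuran-3-carboxylic acid (C2 as in the target, trans) | COC(=O)c1cc(OCc2ccccc2)c2c(c1)O[C@H](c1ccc3OC(c4ccccc4)(c4ccccc4)Oc3c1)[C@H]2C(=O)O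
A9 | alternative 3 | methyl 5-(benzyloxy)-3-diazo-2-(2,2-diphenyl-1,3-benzodioxol-5-yl)-4-oxochromane-7-carboxylate (C2 as in the target) | COC(=O)c1cc(OCc2ccccc2)c2C(=O)C(=[N+]=[N-])[C@@H](c3ccc4OC(c5ccccc5)(c5ccccc5)Oc4c3)Oc2c1
A10 | alternative 3 | (2S)-eriodictyol | O=C1C[C@@H](c2ccc(O)c(O)c2)Oc2cc(O)cc(O)c12
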